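**Retrosynthetic overview** (labdane numbering: ring A = C1–C5 and C10; ring B = C5–C10; C17 = ester carbon on C8; C20 = methyl on C10)
1. The C6=C7 alkene comes from syn-dehydration of an axial C6 carbinol, hence from a C6 ketone; the E-enoate of the side chain comes from a Wittig reaction on an acetoxymethyl ketone.
2. C9–H comes from radical denitration; the C9–C11 bond comes from Michael addition of a C9 nitronate (a carbanion beta to the C17 ester) to acetoxymethyl vinyl ketone.
3. Ring B comes from annulation of a ring-A 2-aminodiene with methyl (E)-3-nitroacrylate, which acts as an ester alpha-cation: C7–C8 first (ketone alpha-carbon to ester alpha-carbon), then C9–C10.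
4. Ring order: ring A is bought (β-cyclocitral); ring B is the only ring made. The prolinol-ether auxiliary sets C8, which relays to C10, C9 and C5.

Assumption: the (S)-auxiliary is taken to give the (8S) Michael adduct; if the sense proved opposite, its commercially available enantiomer would be used with nothing else changed.

**Step 1**
Reactants: 1 β-cyclocitral (2,6,6-trimethylcyclohex-1-ene-1-carbaldehyde)
Product: 2 1-(2,6,6-trimethylcyclohex-1-en-1-yl)ethan-1-ol (racemic)
Conditions: MeMgBr, Et2O, 0 °C; aq. NH4Cl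
Reagents that add atoms: methylmagnesium bromide, C[Mg]Br
Why: Grignard 1,2-addition to the hindered enal gives the allylic carbinol, whose racemic centre is removed in step 2.

**Step 2**
Reactants: 2 1-(2,6,6-trimethylcyclohex-1-en-1-yl)ethan-1-ol
Product: 3 1-(2,6,6-trimethylcyclohex-1-en-1-yl)ethan-1-one
Conditions: MnO2 (excess), CH2Cl2, rt
Reagents that add atoms: none
Why: MnO2 oxidation of an allylic alcohol gives the methyl ketone without touching the tetrasubstituted alkene; no stereocentre remains.

**Step 3**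
Reactants: 3 1-(2,6,6-trimethylcyclohex-1-en-1-yl)ethan-1-one
Product: 4 (2S)-2-(methoxymethyl)-1-[1-(2,6,6-trimethylcyclohex-1-en-1-yl)ethenyl]pyrrolidine (used crude after filtration and evaporation)
Conditions: (2S)-2-(methoxymethyl)pyrrolidine, TiCl4, Et3N, toluene, 0 °C → rt
Reagents that add atoms: (2S)-2-(methoxymethyl)pyrrolidine, COC[C@@H]1CCCN1
Why: TiCl4-mediated enamine condensation (White–Weingarten) of the hindered ketone occurs on the methyl side and gives the cross-conjugated 2-aminodiene carrying the bought (S)-stereocentre; no new stereocentre forms.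

**Step 4**
Reactants: 5 methyl acrylate
Product: 7 methyl (E)-3-nitroprop-2-enoate, via methyl 2-iodo-3-nitropropanoate 6 (not isolated)
Conditions: N2O4, I2, Et2O, 0 °C; then NaOAc, Et2O, 0 °C → rt
Reagents that add atoms: dinitrogen tetroxide, O=[N+]([O-])[N+](=O)[O-]
Why: Iodonitration of the acrylate followed by acetate-induced loss of HI (McMurry–Musser nitroacrylate synthesis) gives the thermodynamically favoured E-nitroalkene.

**Step 5**
Reactants: 4 (2S)-2-(methoxymethyl)-1-[1-(2,6,6-trimethylcyclohex-1-en-1-yl)ethenyl]pyrrolidine; 7 methyl (E)-3-nitroprop-2-enoate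
Product: 10 methyl (1R,2S,4aR,8aR)-5,5,8a-trimethyl-1-nitro-4-oxodecahydronaphthalene-2-carboxylate (C9 nitro syn to C20, C8 ester anti to C20, H5 anti to C20), via enamine Michael adduct 8 (not isolated), via bicyclic enamine 9 (not isolated)
Conditions: THF, −78 °C → rt, 16 h; then AcOH/NaOAc buffer (pH 5), H2O, rt
Reagents that add atoms: water, O
Why: Proposed new method: the enamine carbon C7 adds to the carbon of 7 that is beta to nitro (the ester alpha-carbon, so 7 serves as an ester alpha-cation), the resulting nitronate (C9) closes 6-endo onto the conjugated iminium carbon C10, and hydrolysis frees the ketone; the auxiliary fixes C8 in the first bond formation (Seebach–Enders prolinol-ether enamine/nitroalkene Michael), the reversible ring closure puts CO2Me and NO2 equatorial with the C10 methyl axial (setting C10 and C9 relative to C8), and C5 is protonated to the trans ring fusion (equilibrated again in step 7); the closest known reaction type is the formal [4+2] cycloaddition of chiral 2-aminobutadienes with nitroalkenes to give 4-nitrocyclohexanones.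

**Step 6**
Reactants: 11 acetoxyacetyl chloride (2-chloro-2-oxoethyl acetate)
Product: 12 2-oxobut-3-en-1-yl acetate (acetoxymethyl vinyl ketone, used fresh)
Conditions: tributyl(vinyl)stannane, PdCl2(PPh3)2 (2 mol%), THF, 50 °C
Reagents that add atoms: tributyl(vinyl)stannane, C=C[Sn](CCCC)(CCCC)CCCC
Why: Stille acylation of the acid chloride with the vinylstannane gives the vinyl ketone; no stereocentre.

**Step 7**
Reactants: 10 methyl (1R,2S,4aR,8aR)-5,5,8a-trimethyl-1-nitro-4-oxodecahydronaphthalene-2-carboxylate; 12 2-oxobut-3-en-1-yl acetate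
Product: 13 methyl (1R,2S,4aR,8aR)-1-[4-(acetyloxy)-3-oxobutyl]-5,5,8a-trimethyl-1-nitro-4-oxodecahydronaphthalene-2-carboxylate (C11 anti to C20, nitro syn to C20)
Conditions: 1,1,3,3-tetramethylguanidine (0.1 equiv), MeCN, 0 °C
Reagents that add atoms: none
Why: Base-catalysed nitro-Michael addition of the C9 nitronate (an ester homoenolate equivalent) to the unhindered vinyl ketone forms C9–C11 anti to the axial C10 methyl; this C9 configuration is reset in step 9, and the base keeps C5 at the trans ring fusion.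

**Step 8**
Reactants: 13 methyl (1R,2S,4aR,8aR)-1-[4-(acetyloxy)-3-oxobutyl]-5,5,8a-trimethyl-1-nitro-4-oxodecahydronaphthalene-2-carboxylate
Product: 14 methyl (1R,2S,4aR,8aR)-1-[(3E)-3-[(acetyloxy)methyl]-5-methoxy-5-oxopent-3-en-1-yl]-5,5,8a-trimethyl-1-nitro-4-oxodecahydronaphthalene-2-carboxylate
Conditions: Ph3P=CHCO2Me, toluene, 60 °C
Reagents that add atoms: methyl (triphenylphosphoranylidene)acetate, COC(=O)C=P(c1ccccc1)(c1ccccc1)c1ccccc1
Why: Wittig olefination with the stabilised ylide is selective for the activated alpha-acetoxy ketone over the hindered ring ketone and gives the E-enoate (CH2OAc trans to CO2Me), as is usual for alpha-oxygenated ketones.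

**Step 9**
Reactants: 14 the tertiary nitro compound from step 8
Product: 15 methyl (1R,2S,4aR,8aS)-1-[(3E)-3-[(acetyloxy)methyl]-5-methoxy-5-oxopent-3-en-1-yl]-5,5,8a-trimethyl-4-oxodecahydronaphthalene-2-carboxylate (side chain syn to C20)
Conditions: Bu3SnH, AIBN, benzene, 80 °C
Reagents that add atoms: none
Why: Ono–Tanner radical denitration gives the C9 radical, which takes hydrogen from Bu3SnH axially on the face anti to the C10 methyl, leaving the side chain equatorial and syn to that methyl.

**Step 10**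
Reactants: 15 the C6 ketone from step 9
Product: 16 methyl (1R,2S,4S,4aR,8aS)-1-[(3E)-3-[(acetyloxy)methyl]-5-methoxy-5-oxopent-3-en-1-yl]-4-hydroxy-5,5,8a-trimethyldecahydronaphthalene-2-carboxylate (C6 hydroxyl axial, syn to C20)
Conditions: NaBH4, MeOH/THF (1:4), −20 °C
Reagents that add atoms: none
Why: Chemoselective borohydride reduction: hydride attacks the C6 ketone from the face opposite the axial C10 and C4 methyls and gives the axial alcohol, while esters, enoate and acetate survive at low temperature.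

**Step 11**
Reactants: 16 the axial C6 alcohol from step 10
Product: 17 methyl (1R,2S,4aR,8aS)-1-[(3E)-3-[(acetyloxy)methyl]-5-methoxy-5-oxopent-3-en-1-yl]-5,5,8a-trimethyl-1,2,4a,5,6,7,8,8a-octahydronaphthalene-2-carboxylate (target)
Conditions: Burgess reagent (methyl N-(triethylammoniosulfonyl)carbamate), toluene, 60 °C
Reagents that add atoms: none
Why: Burgess dehydration is an intramolecular syn elimination, and the axial C6 sulfamate has a syn hydrogen only on C7 (H5 is anti-periplanar), so the C6=C7 alkene forms without touching the C8 stereocentre.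

**Compound list**
1 | β-cyclocitral (2,6,6-trimethylcyclohex-1-ene-1-carbaldehyde) | CC1=C(C=O)C(C)(C)CCC1 | starting material
2 | 1-(2,6,6-trimethylcyclohex-1-en-1-yl)ethan-1-ol (racemic) | CC(O)C1=C(C)CCCC1(C)C | intermediate
3 | 1-(2,6,6-trimethylcyclohex-1-en-1-yl)ethan-1-one | CC(=O)C1=C(C)CCCC1(C)C | intermediate
4 | (2S)-2-(methoxymethyl)-1-[1-(2,6,6-trimethylcyclohex-1-en-1-yl)ethenyl]pyrrolidine | C=C(C1=C(C)CCCC1(C)C)N1CCC[C@H]1COC | intermediate
5 | methyl acrylate | C=CC(=O)OC | starting material
6 | methyl 2-iodo-3-nitropropanoate (racemic, not isolated) | COC(=O)C(I)C[N+](=O)[O-] | intermediate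
7 | methyl (E)-3-nitroprop-2-enoate | COC(=O)/C=C/[N+](=O)[O-] | intermediate
8 | methyl (2S)-4-[(2S)-2-(methoxymethyl)pyrrolidin-1-yl]-2-(nitromethyl)-4-(2,6,6-trimethylcyclohex-1-en-1-yl)but-3-enoate (enamine geometry not defined, not isolated) | [O-][N+](=O)C[C@@H](C(=O)OC)C=C(N1CCC[C@H]1COC)C1=C(C)CCCC1(C)C | intermediate
9 | methyl (1R,2S,8aR)-4-[(2S)-2-(methoxymethyl)pyrrolidin-1-yl]-5,5,8a-trimethyl-1-nitro-1,2,3,5,6,7,8,8a-octahydronaphthalene-2-carboxylate (not isolated) | [O-][N+](=O)[C@@H]1[C@@H](C(=O)OC)CC(N3CCC[C@H]3COC)=C2C(C)(C)CCC[C@@]12C | intermediate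
10 | methyl (1R,2S,4aR,8aR)-5,5,8a-trimethyl-1-nitro-4-oxodecahydronaphthalene-2-carboxylate | [O-][N+](=O)[C@@H]1[C@@H](C(=O)OC)CC(=O)[C@@H]2C(C)(C)CCC[C@@]12C | intermediate
11 | acetoxyacetyl chloride | CC(=O)OCC(=O)Cl | starting material
12 | 2-oxobut-3-en-1-yl acetate | C=CC(=O)COC(C)=O | intermediate
13 | methyl (1R,2S,4aR,8aR)-1-[4-(acetyloxy)-3-oxobutyl]-5,5,8a-trimethyl-1-nitro-4-oxodecahydronaphthalene-2-carboxylate | CC(=O)OCC(=O)CC[C@@]1([N+](=O)[O-])[C@@H](C(=O)OC)CC(=O)[C@@H]2C(C)(C)CCC[C@@]12C | intermediate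
14 | methyl (1R,2S,4aR,8aR)-1-[(3E)-3-[(acetyloxy)methyl]-5-methoxy-5-oxopent-3-en-1-yl]-5,5,8a-trimethyl-1-nitro-4-oxodecahydronaphthalene-2-carboxylate | COC(=O)/C=C(\CC[C@@]1([N+](=O)[O-])[C@@H](C(=O)OC)CC(=O)[C@@H]2C(C)(C)CCC[C@@]12C)COC(C)=O | intermediate
15 | methyl (1R,2S,4aR,8aS)-1-[(3E)-3-[(acetyloxy)methyl]-5-methoxy-5-oxopent-3-en-1-yl]-5,5,8a-trimethyl-4-oxodecahydronaphthalene-2-carboxylate | COC(=O)/C=C(\CC[C@@H]1[C@@H](C(=O)OC)CC(=O)[C@@H]2C(C)(C)CCC[C@@]12C)COC(C)=O | intermediate
16 | methyl (1R,2S,4S,4aR,8aS)-1-[(3E)-3-[(acetyloxy)methyl]-5-methoxy-5-oxopent-3-en-1-yl]-4-hydroxy-5,5,8a-trimethyldecahydronaphthalene-2-carboxylate | COC(=O)/C=C(\CC[C@@H]1[C@@H](C(=O)OC)C[C@H](O)[C@@H]2C(C)(C)CCC[C@@]12C)COC(C)=O | intermediate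
17 | methyl (1R,2S,4aR,8aS)-1-[(3E)-3-[(acetyloxy)methyl]-5-methoxy-5-oxopent-3-en-1-yl]-5,5,8a-trimethyl-1,2,4a,5,6,7,8,8a-octahydronaphthalene-2-carboxylate | COC(=O)/C=C(\CC[C@@H]1[C@@H](C(=O)OC)C=C[C@@H]2C(C)(C)CCC[C@@]12C)COC(C)=O | target

**Step count and risks**
Total steps: 11 (nine in the main line, two for the fragments 7 and 12). Longest linear sequence: 9 steps (steps 1, 2, 3, 5, 7, 8, 9, 10, 11).

Most likely to fail, first: step 5. The ring closure must form the quaternary C10 on a hindered ring carbon whose iminium is twisted out of conjugation, and the absolute configuration rests on auxiliary control at C8 plus a relay to C10. The fallback sets out from 3 and returns at 10. Kinetic enolisation of 3 with LiN(iPr)2 and silylation with TBSCl gives the silyl dienol ether tert-butyl(dimethyl){[1-(2,6,6-trimethylcyclohex-1-en-1-yl)ethenyl]oxy}silane F1. A Mukaiyama–Michael addition of F1 to 7, catalysed by Cu(OTf)2 with chiral tert-butyl-bis(oxazoline) of the sense that leads to the (2S) product (the nitroacrylate binds divalent copper through nitro and ester oxygens), gives after desilylation the open-chain nitro enone methyl (2S)-2-(nitromethyl)-4-oxo-4-(2,6,6-trimethylcyclohex-1-en-1-yl)butanoate F2. DBU in MeCN then closes ring B by a separate 6-endo nitro-Michael addition under thermodynamic control (CO2Me equatorial) to give 10.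

Second: step 7. The nitronate is flanked by a quaternary carbon, and the beta-nitro ester can lose HNO2 or undergo retro-Michael ring opening under base. The fallback sets out from 10 and returns at 13. The nitronate of 10 is added to acrolein, the smallest and most reactive acceptor, to give the aldehyde methyl (1R,2S,4aR,8aR)-5,5,8a-trimethyl-1-nitro-4-oxo-1-(3-oxopropyl)decahydronaphthalene-2-carboxylate F3. Thiazolium-carbene-catalysed hydroxymethylation of F3 with paraformaldehyde (acyl-anion addition of the Breslow intermediate to formaldehyde) gives the hydroxymethyl ketone methyl (1R,2S,4aR,8aR)-1-(4-hydroxy-3-oxobutyl)-5,5,8a-trimethyl-1-nitro-4-oxodecahydronaphthalene-2-carboxylate F4. Acetylation with Ac2O and pyridine gives 13.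

Third: step 11. The axial C6 hydroxyl is shielded by two syn-axial methyls and its sulfamate may ionise and rearrange instead of eliminating. The fallback sets out from 15 and returns at 17, bypassing 16. KN(SiMe3)2 and Comins' reagent at −78 °C (kinetic deprotonation at C7) give the C6 enol triflate of 15, methyl (1R,2R,4aR,8aS)-1-[(3E)-3-[(acetyloxy)methyl]-5-methoxy-5-oxopent-3-en-1-yl]-5,5,8a-trimethyl-4-{[(trifluoromethyl)sulfonyl]oxy}-1,2,4a,5,6,7,8,8a-octahydronaphthalene-2-carboxylate F5. F5 is reduced with Pd(OAc)2, PPh3, HCO2H and Bu3N in DMF at 40 °C (formate reduction of the vinyl triflate at zerovalent palladium) to give 17. The reaction is kept short and cool because the allylic acetate can also ionise at palladium.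

**Further compounds**
F1 | step 5 | tert-butyl(dimethyl){[1-(2,6,6-trimethylcyclohex-1-en-1-yl)ethenyl]oxy}silane | C=C(O[Si](C)(C)C(C)(C)C)C1=C(C)CCCC1(C)C
F2 | step 5 | methyl (2S)-2-(nitromethyl)-4-oxo-4-(2,6,6-trimethylcyclohex-1-en-1-yl)butanoate | [O-][N+](=O)C[C@@H](C(=O)OC)CC(=O)C1=C(C)CCCC1(C)C
F3 | step 7 | methyl (1R,2S,4aR,8aR)-5,5,8a-trimethyl-1-nitro-4-oxo-1-(3-oxopropyl)decahydronaphthalene-2-carboxylate | O=CCC[C@@]1([N+](=O)[O-])[C@@H](C(=O)OC)CC(=O)[C@@H]2C(C)(C)CCC[C@@]12C
F4 | step 7 | methyl (1R,2S,4aR,8aR)-1-(4-hydroxy-3-oxobutyl)-5,5,8a-trimethyl-1-nitro-4-oxodecahydronaphthalene-2-carboxylate | OCC(=O)CC[C@@]1([N+](=O)[O-])[C@@H](C(=O)OC)CC(=O)[C@@H]2C(C)(C)CCC[C@@]12C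
F5 | step 11 | methyl (1R,2R,4aR,8aS)-1-[(3E)-3-[(acetyloxy)methyl]-5-methoxy-5-oxopent-3-en-1-yl]-5,5,8a-trimethyl-4-{[(trifluoromethyl)sulfonyl]oxy}-1,2,4a,5,6,7,8,8a-octahydronaphthalene-2-carboxylate | COC(=O)/C=C(\CC[C@@H]1[C@@H](C(=O)OC)C=C(OS(=O)(=O)C(F)(F)F)[C@@H]2C(C)(C)CCC[C@@]12C)COC(C)=O
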